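**Leftover.** Once product is counted, what stays over in the amber and green readings is a thin column of target: 1.9% beside 15.4% product at 1.0 min in amber. At 8.0 min the two runs read 79.2% and 78.7% product from different charges, so I reckon in percent of the charge and carry that to the flask.

| setting | amber | green | flask |
|---|---|---|---|
| substrate | 0.14 M | 0.22 M | 0.10 M |
| remark | run made earlier | run made earlier |  |
| time |  |  | 8.0 min |

| run | time / min | over-reaction product / % | target / % |
|---|---|---|---|
| amber | 1.00 | 15.4 | 1.9 |
| amber | 3.00 | 42.9 | 1.3 |
| amber | 5.00 | 61.4 | 1.3 |
| amber | 8.00 | 79.2 | 0.1 |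
| green | 1.00 | 15.1 | 1.8 |
| green | 3.00 | 43.1 | 1.8 |
| green | 5.00 | 61.1 | 1.0 |
| green | 8.00 | 78.7 | 0.8 |

(scatter of a reading: 0.3 percentage points)

- share of over-reaction product in over-reaction product plus target at 10 s
- share of over-reaction product in over-reaction product plus target at 1.0 min
- share of over-reaction product in over-reaction product plus target at 8.0 min

**Drain constant.** The proposed step into product starts from target, so I let product rise as fast as target drains, and I read the constant of that drain off the two runs. Product gained from 1.0 min to 8.0 min, pooled over both runs and divided by the area under target, gives the drain constant, product made per minute per unit of target, 7.49 min⁻¹.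

**Chain.** At 1.0 min the pooled readings give a share of 89.2%. The rest, not yet product, reads as falling at 0.203 min⁻¹ over the last interval of the two runs. Taking target late on as quasi-steady (the quasi-steady state: what feeds it equals what drains it), I estimate target in the flask at 8.0 min near 0.571%, a share of 99.3%. At 10 s the clock reads 1.25 target lifetimes, and a steady feed gives 42.9%.

**Weak link.** The early feed in the two runs does not look steady: pooled, product plus target reads 17.1% at 1.0 min, less than the 18.4% that 0.203 min⁻¹ gives from the start. A feed rising from nothing gives 31.3%, so I commit to the middle, 37.1%.

**Result.** The forecast says 35% (from 15% to 50%), 89% and 99.4%, starting from “The two runs overlay despite different charges”. The flask gives 39.0%, 88.4% and 99.4%.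

    target → over-reaction product (k = 0.138 s⁻¹)
    substrate → intermediate A (k = 0.0708 s⁻¹)
    intermediate B → target (k = 0.0274 s⁻¹)
    intermediate D ⇌ intermediate E (K = 0.351, k = 0.108 s⁻¹)
    intermediate E → target (k = 0.0244 s⁻¹)
    substrate ⇌ intermediate C (K = 3.05, k = 0.135 s⁻¹)
    intermediate A ⇌ intermediate D (K = 0.925, k = 0.0360 s⁻¹)
    substrate → intermediate B (k = 0.0385 s⁻¹)
    intermediate B ⇌ intermediate D (K = 40.0, k = 0.0320 s⁻¹)

**Early feed.** With 7.49 min⁻¹, 10 s is 1.25 lifetimes, and the flask's 39.0% stands between my 31.3% and 42.9%. The largest single effect I can show there is the reaction of substrate to intermediate B: the same run without it gives 26.2%. That route puts target into the flask early.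

**Second flask.** For a neighbour flask with 0.025 M substrate, below the charges of both runs, I carry over 7.49 min⁻¹ on the strength of the overlay, so I expect 99.3% at 8.0 min and between 31.3% and 42.9% at 10 s. The neighbour flask gives 99.4% and 39.0%.

Readings and results are calculated for substances that don't exist, noise included.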